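**Plan**
- Ring numbering: O1, C2 (OMe), C3 (Et), C4 (C=O), C5 (Me), C6 (side chain); side chain C1' (on C6) to C11'. The retrosynthesis first cuts the C6–C1' bond, giving the complete C6–H pyranone and the complete side chain as a terminal alkene.
- The pyranone is then cut at the methoxy O–CH3 bond, the O1–C2 lactone bond and the C5–C6 bond (a formyl carbon on the γ-carbon of a β-keto ester). The chain is cut at the acetate and at C8'–C9' (epoxide opening).
- Forward: β-keto ester ethylation, dianion formylation and lactonisation to the 4-hydroxy-2-pyranone, then O-methylation to the α-methoxy-γ-pyrone. Separately, Cu-catalysed Grignard opening of (S)-propylene oxide and acetylation. The two halves are joined last.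
- Enabling feature: C6–H is the only C–H on the 4H-pyran-4-one ring. It sits on the C5=C6 enol-ether double bond, α to O1 and β to the C4 carbonyl. A Lewis acid on the C4 carbonyl oxygen makes the ring pyrylium-like, so Ni(0) can add this C–H anti-Markovnikov across the terminal alkene of the chain.
- Neither partner needs a halide, metal handle or protecting group. The single (S) centre comes from (S)-propylene oxide and is never touched afterwards.

Key step: step 6

Remark: compounds 1, 7 and 8 are taken as commercial; the C2 centre of 2 and the centres of 4 are racemic and vanish on ring formation.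

**Step 1**
Reactants: 1 methyl 3-oxopentanoate
Product: 2 methyl 2-ethyl-3-oxopentanoate (racemic)
Conditions: EtI (1.0 eq), K2CO3, acetone, reflux
Reagents that add atoms: iodoethane CCI
Why: Acetoacetic-ester type C-alkylation of the doubly activated C2 methylene by SN2 on a primary iodide is routine, and keeping the iodide limiting holds back dialkylation.

**Step 2**
Reactants: 2 methyl 2-ethyl-3-oxopentanoate
Product: 5 3-ethyl-4-hydroxy-5-methyl-2H-pyran-2-one, via sodium lithium dianion 3 (not isolated), via formyl keto ester 4 (not isolated)
Conditions: NaH, THF, 0 °C; n-BuLi, 0 °C; HCO2Me, −78 to 0 °C; aq. HCl; crude 4 in PhMe, DBU, 60 °C; aq. HCl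
Reagents that add atoms: methyl formate COC=O
Why: The γ-carbanion of the β-keto ester dianion is its more nucleophilic site and undergoes Claisen formylation at C4 (the methoxide set free deprotonates the new 1,3-dicarbonyl), and the chelated Z-enol of the resulting aldehyde then lactonises onto the methyl ester under DBU, the standard 3,5-dioxo ester to 4-hydroxy-2-pyranone closure.

**Step 3**
Reactants: 5 3-ethyl-4-hydroxy-5-methyl-2H-pyran-2-one
Product: 6 3-ethyl-2-methoxy-5-methyl-4H-pyran-4-one
Conditions: MeOTf (1.1 eq), CH2Cl2, 0 °C to rt; aq. NaHCO3
Reagents that add atoms: methyl trifluoromethanesulfonate COS(=O)(=O)C(F)(F)F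
Why: Under neutral conditions the hard methylating agent attacks the most basic oxygen of the hydroxypyranone, the C2 lactone carbonyl oxygen, and loss of the 4-OH proton gives the α-methoxy-γ-pyrone, the known regiochemical outcome of MeOTf or MeOSO2F methylation of 4-hydroxy-2-pyranones.

**Step 4**
Reactants: 7 8-bromooct-1-ene; 8 (S)-2-methyloxirane
Product: 10 (S)-undec-10-en-2-ol, via oct-7-enylmagnesium bromide 9 (not isolated)
Conditions: Mg, THF, 40 °C; CuI (10 mol%), 8, −30 to 0 °C; H2O
Reagents that add atoms: none
Why: Copper-catalysed Grignard opening of a terminal epoxide is an SN2 attack at the unsubstituted CH2, so the C–O stereocentre of (S)-propylene oxide is not involved and is carried unchanged into the (S)-alcohol.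

**Step 5**
Reactants: 10 (S)-undec-10-en-2-ol
Product: 11 (S)-undec-10-en-2-yl acetate
Conditions: Ac2O, Et3N, DMAP (5 mol%), CH2Cl2, 0 °C to rt
Reagents that add atoms: acetic anhydride CC(=O)OC(C)=O
Why: DMAP-catalysed acylation of a secondary alcohol takes place at oxygen only, so the (S) configuration is retained.

**Step 6**
Reactants: 6 3-ethyl-2-methoxy-5-methyl-4H-pyran-4-one; 11 (S)-undec-10-en-2-yl acetate
Product: 12 (S)-11-(5-ethyl-6-methoxy-3-methyl-4-oxo-4H-pyran-2-yl)undecan-2-yl acetate (target)
Conditions: Ni(cod)2 (10 mol%), IPr [1,3-bis(2,6-diisopropylphenyl)imidazol-2-ylidene] (10 mol%), MAD [methylaluminium bis(2,6-di-tert-butyl-4-methylphenoxide)] (20 mol%), 11 (1.5 eq), PhMe, 100 °C, sealed tube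
Reagents that add atoms: none
Why: Proposed new method: MAD binds the C4 carbonyl oxygen of 6, the most Lewis-basic site of this vinylogous carbonate, which gives the ring 4-aluminoxypyrylium character and acidifies C6–H; Ni(0)–IPr then binds the C5=C6 bond together with the terminal alkene of 11, the C6 hydrogen is passed to the internal alkene carbon by ligand-to-ligand hydrogen transfer, and C(sp2)–C(sp3) reductive elimination from the (pyran-6-yl)(n-alkyl)nickel(II) species forms the C6–C1' bond and returns Ni(0). The closest known reaction type is the Ni(0)/aluminium Lewis acid catalysed linear C–H alkylation of 2-pyridones at C6, of 4-pyridones at C2 and of pyridines at C4 with 1-alkenes; a 4-pyranone has not been used, but it offers the same carbonyl-bound Lewis acid, the same heteroatom-flanked C–H and a less aromatic, better π-binding C5=C6 bond. No ring is closed and no stereocentre is formed, and the (S)-acetoxy carbon is remote from the reacting alkene and is not affected. The step needs linear over branched selectivity, which the bulky NHC should secure by favouring hydrogen transfer to the internal carbon and reductive elimination from the primary alkylnickel, while site selectivity is fixed by the substrate because C3 and C5 carry ethyl and methyl and C6–H is the only ring C–H. It also needs chemoselectivity against the acetate and the C2–OMe group, for which the plan relies on a bulky, catalytic, poorly methyl-transferring Lewis acid that prefers the far more basic pyranone carbonyl, and on the absence of any transmetallating nucleophile.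

**Compound list**
1 | methyl 3-oxopentanoate | CCC(=O)CC(=O)OC | starting material
2 | methyl 2-ethyl-3-oxopentanoate (racemic) | CCC(=O)C(CC)C(=O)OC | intermediate
3 | sodium lithium dianion (bis-enolate) of 2, not isolated | CC=C([O-])C(CC)=C([O-])OC.[Na+].[Li+] | intermediate
4 | methyl 2-ethyl-4-methyl-3,5-dioxopentanoate (stereoisomer and enol mixture), not isolated | CCC(C(=O)OC)C(=O)C(C)C=O | intermediate
5 | 3-ethyl-4-hydroxy-5-methyl-2H-pyran-2-one | CCC1=C(O)C(C)=COC1=O | intermediate
6 | 3-ethyl-2-methoxy-5-methyl-4H-pyran-4-one | CCC1=C(OC)OC=C(C)C1=O | intermediate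
7 | 8-bromooct-1-ene | C=CCCCCCCBr | starting material
8 | (S)-2-methyloxirane ((S)-propylene oxide) | C[C@H]1CO1 | starting material
9 | oct-7-en-1-ylmagnesium bromide, not isolated | C=CCCCCCC[Mg]Br | intermediate
10 | (S)-undec-10-en-2-ol | C=CCCCCCCC[C@H](C)O | intermediate
11 | (S)-undec-10-en-2-yl acetate | C=CCCCCCCC[C@H](C)OC(C)=O | intermediate
12 | (S)-11-(5-ethyl-6-methoxy-3-methyl-4-oxo-4H-pyran-2-yl)undecan-2-yl acetate | CCc1c(OC)oc(CCCCCCCCC[C@H](C)OC(C)=O)c(C)c1=O | target

**Step count**
Total: 6 steps. Longest linear sequence: 4 steps (1, 2, 3, 6); the side-chain branch is 3 steps (4, 5, 6).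

**Steps most likely to fail**

Step 6 (proposed new method). The pyranone C–H may not be activated well enough, the nickel hydride may walk the alkene inward and give branched or unreactive internal isomers, or the Lewis acid and nickel may cleave the C2 methoxy group. The fallback uses known reaction types and sets out from 6 and 11. Pyranone 6 is zincated at C6 with TMPZnCl·LiCl (THF, 25 °C), as practised for the C2–H of chromones, to give (5-ethyl-6-methoxy-3-methyl-4-oxo-4H-pyran-2-yl)zinc chloride F1. Iodinolysis with I2 gives 3-ethyl-6-iodo-2-methoxy-5-methyl-4H-pyran-4-one F2. Separately, 11 is hydroborated with 9-BBN-H (THF, rt) to (S)-11-(9-borabicyclo[3.3.1]nonan-9-yl)undecan-2-yl acetate F3. B-alkyl Suzuki–Miyaura coupling of F2 with F3 (PdCl2(dppf), K3PO4, DMF/THF/H2O, rt) forms the same C6–C1' bond and comes back to the route at 12.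

Step 2. The formylated product may transfer a proton to unreacted dianion and stall the reaction, formylation may occur at oxygen, or the aldehyde enol may lactonise incompletely. The fallback sets out from 2 and introduces the one-carbon unit under neutral conditions. Condensation at the C4 methylene with tert-butoxybis(dimethylamino)methane (Bredereck's reagent; PhMe, 80 °C) should give methyl (E)-5-(dimethylamino)-2-ethyl-4-methyl-3-oxopent-4-enoate F4. Aqueous acid (2 M HCl, THF, 50 °C) then hydrolyses the enamine and closes the lactone, coming back to the route at 5.

Step 3. Methylation may occur at the 4-oxygen and give the 4-methoxy-2-pyranone isomer, or the product may be methylated further to a pyrylium salt. The fallback avoids the methylation altogether. It sets out from 4, isolated after the first acidic work-up of step 2. Dehydrative cyclisation with PPh3/CCl4 (THF, reflux) activates the aldehyde enol oxygen, the ester carbonyl oxygen closes the ring as O1, and the ester methoxy group is retained as the C2–OMe. This comes back to the route at 6 and makes no new compound.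

**Further compounds**
F1 | step 6 | (5-ethyl-6-methoxy-3-methyl-4-oxo-4H-pyran-2-yl)zinc chloride | CCC1=C(OC)OC([Zn]Cl)=C(C)C1=O
F2 | step 6 | 3-ethyl-6-iodo-2-methoxy-5-methyl-4H-pyran-4-one | CCC1=C(OC)OC(I)=C(C)C1=O
F3 | step 6 | (S)-11-(9-borabicyclo[3.3.1]nonan-9-yl)undecan-2-yl acetate | B1(CCCCCCCCC[C@H](C)OC(C)=O)C2CCCC1CCC2
F4 | step 2 | methyl (E)-5-(dimethylamino)-2-ethyl-4-methyl-3-oxopent-4-enoate (racemic) | CCC(C(=O)OC)C(=O)/C(C)=C/N(C)C
F0 | step 3 | none | none
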